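**Retrosynthetic overview**
1. Target 17 ⇒ open-chain (4R,6R)-trienone acid 16 by an intramolecular [4+2] disconnection: target bonds C4–C5 and C3a–C7a are cut, so the cyclohexene and the trans-fused cyclopentanone open together.
2. 16 ⇒ δ-hydroxy acid 15 (oxidation level) ⇒ aldehyde 11 + bis-silyl dienolate 13 of 2-ethylhex-2-enoic acid (vinylogous aldol).
3. 11 ⇒ ester 10 ⇒ trienylcopper 9 + (R)-lactate triflate 8 (SN2 with inversion; the only chiral-pool stereocentre).
4. 9 ⇒ dienyne 6 ⇒ enyne 2 ⇒ cinnamaldehyde 1; two successive syn-ethylcuprations of terminal alkynes build both trisubstituted E-alkenes.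
5. Ring order: no ring exists before step 9; the six- and five-membered rings form in that one operation.

Assumption: the target is numbered as a 1H-indene-4-carboxylic acid, which makes it (1R,3R,3aS,4S,5R,7aS); where an auxiliary's sense of induction is quoted in a fallback, the sense reported for the parent system is assumed to hold.

**Route**

Step 1
Reactants: 1 (E)-cinnamaldehyde
Product: 2 [(1E)-but-1-en-3-yn-1-yl]benzene
Conditions: TMSCHN2, LDA, THF, −78 °C → rt
Reagents that add atoms: (trimethylsilyl)diazomethane, C[Si](C)(C)C=[N+]=[N-]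
Why: Colvin rearrangement, in which lithiated TMS-diazomethane adds to the aldehyde, loss of LiOSiMe3 and N2 gives an alkylidene carbene, and its 1,2-H shift delivers the enyne with the E-alkene untouched.

Step 2
Reactants: 2 [(1E)-but-1-en-3-yn-1-yl]benzene; 3 (bromoethynyl)trimethylsilane
Product: 5 trimethyl[(3E,5E)-4-ethyl-6-phenylhexa-3,5-dien-1-yn-1-yl]silane, via dienylcopper 4 (not isolated)
Conditions: EtMgBr, CuBr·SMe2, Et2O/Me2S, −45 → −20 °C; then 3, TMEDA, THF, −20 °C → rt
Reagents that add atoms: ethylmagnesium bromide, CC[Mg]Br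
Why: Normant carbocupration adds Et and Cu syn across the terminal alkyne with ethyl on the substituted carbon, which fixes the E trisubstituted alkene (styryl trans to Cu), and the alkenylcopper then couples with the 1-bromoalkyne with retention.

Step 3
Reactants: 5 trimethyl[(3E,5E)-4-ethyl-6-phenylhexa-3,5-dien-1-yn-1-yl]silane
Product: 6 [(1E,3E)-3-ethylhexa-1,3-dien-5-yn-1-yl]benzene
Conditions: K2CO3 (cat.), MeOH, rt
Reagents that add atoms: none
Why: Base-catalysed methanolysis of the alkynyl C–Si bond (protodesilylation) frees the terminal alkyne for the second carbometalation without touching the diene.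

Step 4
Reactants: 7 ethyl (R)-lactate
Product: 8 ethyl (2R)-2-[(trifluoromethanesulfonyl)oxy]propanoate
Conditions: Tf2O, 2,6-lutidine, CH2Cl2, −78 → 0 °C
Reagents that add atoms: trifluoromethanesulfonic anhydride, O=S(=O)(OS(=O)(=O)C(F)(F)F)C(F)(F)F
Why: O-Sulfonylation of the secondary alcohol with retention gives the lactate triflate, an α-carbonyl-activated electrophile that reacts by SN2.

Step 5
Reactants: 6 [(1E,3E)-3-ethylhexa-1,3-dien-5-yn-1-yl]benzene; 8 ethyl (2R)-2-[(trifluoromethanesulfonyl)oxy]propanoate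
Product: 10 ethyl (2R,3E,5E,7E)-4,6-diethyl-2-methyl-8-phenylocta-3,5,7-trienoate, via trienylcopper 9 (not isolated)
Conditions: EtMgBr, CuBr·SMe2, Et2O/Me2S, −45 → −20 °C; then 8, THF/DMPU, −78 → −20 °C
Reagents that add atoms: ethylmagnesium bromide, CC[Mg]Br
Why: A second Normant syn-ethylcupration sets the C3=C4 E-alkene, and the Cu-mediated SN2 displacement of the α-triflate (known for organocuprates with lactate triflates, extended here to a carbocupration-derived alkenylcopper) goes with inversion, so the (R)-triflate gives the (2R) α-alkenyl ester (descriptor unchanged only because CIP priorities change) that becomes C1 of the target.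

Step 6
Reactants: 10 ethyl (2R,3E,5E,7E)-4,6-diethyl-2-methyl-8-phenylocta-3,5,7-trienoate
Product: 11 (2R,3E,5E,7E)-4,6-diethyl-2-methyl-8-phenylocta-3,5,7-trienal
Conditions: DIBAL-H (1.05 equiv), CH2Cl2, −78 °C; Rochelle salt work-up, used at once
Reagents that add atoms: none
Why: Low-temperature DIBAL-H half-reduction stops at the aluminium hemiacetal, which releases the configurationally labile α-methyl β,γ-unsaturated aldehyde only on work-up, so the C2 centre survives.

Step 7
Reactants: 12 (2E)-2-ethylhex-2-enoic acid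
Product: 13 (3E)-2-ethyl-1,1-bis(trimethylsilyloxy)hexa-1,3-diene
Conditions: LDA (2.2 equiv), THF, −78 → 0 °C; TMSCl, −78 °C → rt
Reagents that add atoms: chlorotrimethylsilane, C[Si](C)(C)Cl
Why: Double deprotonation (carboxylic acid, then γ-CH2) gives the dienediolate, and O-silylation gives the bis-silyl ketene acetal whose 3E geometry is favoured by A(1,3) strain with the 2-ethyl group.

Step 8
Reactants: 11 (2R,3E,5E,7E)-4,6-diethyl-2-methyl-8-phenylocta-3,5,7-trienal; 13 (3E)-2-ethyl-1,1-bis(trimethylsilyloxy)hexa-1,3-diene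
Product: 15 (2E,4R,5S,6R,7E,9E,11E)-2,4,8,10-tetraethyl-5-hydroxy-6-methyl-12-phenyldodeca-2,7,9,11-tetraenoic acid, via bis-silylated aldol adduct 14 (not isolated)
Conditions: B(C6F5)3 (10 mol %), CH2Cl2, −78 °C; then 1 M HCl, THF
Reagents that add atoms: none
Why: Vinylogous Mukaiyama aldol reaction in which γ-attack of the 3E-dienolate through an open transition state is expected to give the 4,5-anti adduct under Felkin–Anh control (5,6-syn), which sets C4 as R (C3 of the target) and regenerates the E-enoic acid.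

Step 9
Reactants: 15 (2E,4R,5S,6R,7E,9E,11E)-2,4,8,10-tetraethyl-5-hydroxy-6-methyl-12-phenyldodeca-2,7,9,11-tetraenoic acid
Product: 17 (1R,3R,3aS,4S,5R,7aS)-3,4,5,7-tetraethyl-1-methyl-2-oxo-5-[(E)-2-phenylethenyl]-2,3,3a,4,5,7a-hexahydro-1H-indene-4-carboxylic acid, via trienone acid 16 (not isolated)
Conditions: DMP, CH2Cl2, 0 °C → rt; filter; PhMe, BHT (cat.), 90 °C
Reagents that add atoms: none
Why: Dess–Martin oxidation unveils the ketone tether and the intramolecular Diels–Alder reaction of the unprotected acid then closes the cyclohexene and the trans-fused cyclopentanone together through the carboxyl-endo transition state, with both π-faces dictated by A(1,3) strain at the C6-methyl and C4-ethyl centres and the all-E geometry translating into the (3aS,4S,5R,7aS) array including the vicinal quaternary pair.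

**Compound list**
1 | (E)-cinnamaldehyde | O=C/C=C/c1ccccc1 | starting material
2 | [(1E)-but-1-en-3-yn-1-yl]benzene | C#C/C=C/c1ccccc1 | intermediate
3 | (bromoethynyl)trimethylsilane | C[Si](C)(C)C#CBr | starting material
4 | [(1E,3E)-2-ethyl-4-phenylbuta-1,3-dien-1-yl]copper (MgBr2 complex) | [Cu]/C=C(CC)/C=C/c1ccccc1 | intermediate
5 | trimethyl[(3E,5E)-4-ethyl-6-phenylhexa-3,5-dien-1-yn-1-yl]silane | C[Si](C)(C)C#C/C=C(CC)/C=C/c1ccccc1 | intermediate
6 | [(1E,3E)-3-ethylhexa-1,3-dien-5-yn-1-yl]benzene | C#C/C=C(CC)/C=C/c1ccccc1 | intermediate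
7 | ethyl (R)-lactate | C[C@@H](O)C(=O)OCC | starting material
8 | ethyl (2R)-2-[(trifluoromethanesulfonyl)oxy]propanoate | C[C@@H](OS(=O)(=O)C(F)(F)F)C(=O)OCC | intermediate
9 | [(1E,3E,5E)-2,4-diethyl-6-phenylhexa-1,3,5-trien-1-yl]copper (MgBr2 complex) | [Cu]/C=C(CC)/C=C(CC)/C=C/c1ccccc1 | intermediate
10 | ethyl (2R,3E,5E,7E)-4,6-diethyl-2-methyl-8-phenylocta-3,5,7-trienoate | CCOC(=O)[C@H](C)/C=C(CC)/C=C(CC)/C=C/c1ccccc1 | intermediate
11 | (2R,3E,5E,7E)-4,6-diethyl-2-methyl-8-phenylocta-3,5,7-trienal | O=C[C@H](C)/C=C(CC)/C=C(CC)/C=C/c1ccccc1 | intermediate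
12 | (2E)-2-ethylhex-2-enoic acid | CCC/C=C(CC)/C(=O)O | starting material
13 | (3E)-2-ethyl-1,1-bis(trimethylsilyloxy)hexa-1,3-diene | CC/C=C/C(CC)=C(O[Si](C)(C)C)O[Si](C)(C)C | intermediate
14 | trimethylsilyl (2E,4R,5S,6R,7E,9E,11E)-2,4,8,10-tetraethyl-6-methyl-12-phenyl-5-[(trimethylsilyl)oxy]dodeca-2,7,9,11-tetraenoate | C[Si](C)(C)OC(=O)/C(CC)=C/[C@@H](CC)[C@@H](O[Si](C)(C)C)[C@H](C)/C=C(CC)/C=C(CC)/C=C/c1ccccc1 | intermediate
15 | (2E,4R,5S,6R,7E,9E,11E)-2,4,8,10-tetraethyl-5-hydroxy-6-methyl-12-phenyldodeca-2,7,9,11-tetraenoic acid | OC(=O)/C(CC)=C/[C@@H](CC)[C@@H](O)[C@H](C)/C=C(CC)/C=C(CC)/C=C/c1ccccc1 | intermediate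
16 | (2E,4R,6R,7E,9E,11E)-2,4,8,10-tetraethyl-6-methyl-5-oxo-12-phenyldodeca-2,7,9,11-tetraenoic acid | OC(=O)/C(CC)=C/[C@@H](CC)C(=O)[C@H](C)/C=C(CC)/C=C(CC)/C=C/c1ccccc1 | intermediate
17 | (1R,3R,3aS,4S,5R,7aS)-3,4,5,7-tetraethyl-1-methyl-2-oxo-5-[(E)-2-phenylethenyl]-2,3,3a,4,5,7a-hexahydro-1H-indene-4-carboxylic acid | CCC1=C[C@](/C=C/c2ccccc2)(CC)[C@@](CC)(C(=O)O)[C@H]2[C@H]1[C@@H](C)C(=O)[C@@H]2CC | target

**Totals**
Total steps: 9. Longest linear sequence: 7 (steps 1, 2, 3, 5, 6, 8, 9).

**Three steps most likely to fail**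

Step 9 (thermal cycloaddition of a diene with a cis-ethyl terminus; double-bond migration in the skipped trienone and endo/exo leakage are the dangers). The fallback sets out from 15 and comes back at 17. Acid 15 is esterified with TMSCHN2 to the hydroxy methyl ester F1, which is oxidised with Dess–Martin periodinane to the trienone methyl ester F2. F2 is cyclised at −20 °C with Me2AlCl (Lewis-acid-promoted intramolecular Diels–Alder, which avoids heating and sharpens the ester-endo preference) to the bicyclic methyl ester F3. The hindered ester is then cleaved by SN2 demethylation (LiI, pyridine, reflux) to 17.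

Step 5 (an alkenylcopper of the Normant type may be too sluggish towards the secondary triflate, or ee may erode). The fallback sets out from 9 and comes back at 11. Copper reagent 9 is alkylated with (4R)-4-benzyl-3-(bromoacetyl)-1,3-oxazolidin-2-one to the unsubstituted imide F4. Evans alkylation (NaHMDS, MeI, −78 °C) installs the methyl group under auxiliary control to give the methylated imide F5. LiBH4 releases the primary alcohol F6 together with the auxiliary, and Dess–Martin oxidation of F6 gives 11.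

Step 8 (the C4 configuration rests on substrate control and on γ- over α-attack; a wrong C4 epimer would be mismatched in step 9).

**Further compounds**
F1 | step 9 | methyl (2E,4R,5S,6R,7E,9E,11E)-2,4,8,10-tetraethyl-5-hydroxy-6-methyl-12-phenyldodeca-2,7,9,11-tetraenoate | COC(=O)/C(CC)=C/[C@@H](CC)[C@@H](O)[C@H](C)/C=C(CC)/C=C(CC)/C=C/c1ccccc1
F2 | step 9 | methyl (2E,4R,6R,7E,9E,11E)-2,4,8,10-tetraethyl-6-methyl-5-oxo-12-phenyldodeca-2,7,9,11-tetraenoate | COC(=O)/C(CC)=C/[C@@H](CC)C(=O)[C@H](C)/C=C(CC)/C=C(CC)/C=C/c1ccccc1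
F3 | step 9 | methyl (1R,3R,3aS,4S,5R,7aS)-3,4,5,7-tetraethyl-1-methyl-2-oxo-5-[(E)-2-phenylethenyl]-2,3,3a,4,5,7a-hexahydro-1H-indene-4-carboxylate | CCC1=C[C@](/C=C/c2ccccc2)(CC)[C@@](CC)(C(=O)OC)[C@H]2[C@H]1[C@@H](C)C(=O)[C@@H]2CC
F4 | step 5 | (4R)-4-benzyl-3-[(3E,5E,7E)-4,6-diethyl-8-phenylocta-3,5,7-trienoyl]-1,3-oxazolidin-2-one | O=C(C/C=C(CC)/C=C(CC)/C=C/c1ccccc1)N1[C@H](Cc2ccccc2)COC1=O
F5 | step 5 | (4R)-4-benzyl-3-[(2R,3E,5E,7E)-4,6-diethyl-2-methyl-8-phenylocta-3,5,7-trienoyl]-1,3-oxazolidin-2-one | O=C([C@H](C)/C=C(CC)/C=C(CC)/C=C/c1ccccc1)N1[C@H](Cc2ccccc2)COC1=O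
F6 | step 5 | (2R,3E,5E,7E)-4,6-diethyl-2-methyl-8-phenylocta-3,5,7-trien-1-ol | OC[C@H](C)/C=C(CC)/C=C(CC)/C=C/c1ccccc1
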